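**Retrosynthetic overview**

1. The target comes from chemoselective O‑acylation (primary OH only) of 4‑hydroxy‑4‑(2‑hydroxyethyl)cyclohexanone with palmitoyl chloride.
2. That keto diol comes from an acid‑mediated hydrative ring expansion (cyclopentanone → cyclohexanone, one carbon) of 5‑(2‑hydroxyethyl)bicyclo[3.1.0]hexan‑2‑one, the 2‑hydroxyethyl analogue of sabina ketone.
3. Enabling feature: the cyclopropane C1–C5–C6 is fused to the five‑membered ring across the zero‑bridge bond C1–C5, the carbonyl C2 sits on C1, and the fully substituted C5 carries the side chain. O‑protonation and cleavage of C1–C5 place a tertiary cation on C5 (the future carbinol carbon, para to C=O), and C6 becomes a ring CH2.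
4. The bicyclic ketone comes from Corey–Chaykovsky cyclopropanation of 3‑(2‑hydroxyethyl)cyclopent‑2‑enone, itself made by a Stork–Danheiser sequence (ethyl acetate enolate addition, LiAlH4, acid transposition) on 3‑ethoxycyclopent‑2‑enone.
5. Ring order: five‑membered ring bought → cyclopropane fused on (step 3) → six‑membered ring by enlargement of the five‑membered ring (step 4).

Key step: step 4

Remark on the chemistry: the target has no stereocentre (the carbinol carbon carries two identical ring arms and lies on a mirror plane), so the achiral compound itself is the required single species. Intermediates 4, 5 and 7 are racemic and their stereocentres are erased on the way.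

**Step 1**
Reactants: 1 3‑ethoxycyclopent‑2‑en‑1‑one; 2 ethyl acetate
Product: 4 ethyl 2‑(3‑ethoxy‑1‑hydroxycyclopent‑2‑en‑1‑yl)acetate (racemic), via lithium enolate of ethyl acetate 3 (not isolated)
Conditions: LDA (1.1 equiv), THF, −78 °C; then 1, −78 °C; AcOH (1.1 equiv), −78 °C; aq. NaHCO3; used crude
Reagents that add atoms: none
Why: The lithium enolate of an ester adds 1,2 to the carbonyl of a vinylogous ester at −78 °C (aldol‑type addition, first stage of a Stork–Danheiser sequence); the new carbinol stereocentre forms as a racemate and is erased in step 2.

**Step 2**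
Reactants: 4 ethyl 2‑(3‑ethoxy‑1‑hydroxycyclopent‑2‑en‑1‑yl)acetate
Product: 6 3‑(2‑hydroxyethyl)cyclopent‑2‑en‑1‑one, via diol enol ether 5 (not isolated)
Conditions: LiAlH4, THF, 0 °C; then H2O, 1 M HCl (pH 1), rt
Reagents that add atoms: water, O
Why: LiAlH4 reduces the ester while the ketone is still masked as its enol ether, and aqueous acid then ionises the tertiary allylic alcohol and hydrolyses the ethoxyallyl cation (Stork–Danheiser 1,3‑carbonyl transposition), so the enone appears without any ester/ketone chemoselectivity problem; no stereocentre remains.

**Step 3**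
Reactants: 6 3‑(2‑hydroxyethyl)cyclopent‑2‑en‑1‑one
Product: 7 5‑(2‑hydroxyethyl)bicyclo[3.1.0]hexan‑2‑one (racemic, cis‑fused)
Conditions: Me3S(O)I, NaH, DMSO, rt; then 6, rt to 50 °C
Reagents that add atoms: trimethylsulfoxonium iodide, C[S+](C)(C)=O.[I-]
Why: Corey–Chaykovsky cyclopropanation, i.e. conjugate addition of dimethylsulfoxonium methylide to the enone followed by 3‑exo‑tet displacement of DMSO by the enolate, a reaction established for 3‑alkylcyclopent‑2‑enones; the cis ring fusion is the only one possible, both new stereocentres arise as a racemate, and the un‑ionised hydroxyl is a spectator.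

**Step 4**
Reactants: 7 5‑(2‑hydroxyethyl)bicyclo[3.1.0]hexan‑2‑one
Product: 8 4‑hydroxy‑4‑(2‑hydroxyethyl)cyclohexan‑1‑one
Conditions: HClO4 (1–2 M in H2O), 25–40 °C; then NaHCO3, NaCl, EtOAc extraction
Reagents that add atoms: water, O
Why: Protonation of the C2 carbonyl makes 7 a 2‑hydroxy‑substituted cyclopropylcarbinyl cation, and heterolysis of the strained zero‑bridge bond C1–C5 (shared by the three‑ and five‑membered rings) turns the cyclopentanone into the enol of a cyclohexanone while the charge moves to C5, the one fully substituted cyclopropane carbon; water adds to this tertiary cation and the enol ketonises, so the ring enlargement, the 1,4‑relationship of C=O and carbinol, and the tertiary hydroxyl should all arise in one operation. The closest known reaction type is the acid‑mediated cyclopropylcarbinyl‑to‑homoallyl ring enlargement of the thujane skeleton to the p‑menthane skeleton (sabinene or sabinene hydrate to terpinen‑4‑ol, sabina ketone to 4‑isopropylcyclohexenones), i.e. homoconjugate addition of H–OH to a cyclopropyl ketone. No ring is closed by a new bond: the six‑membered ring is the old five‑membered ring enlarged by the former cyclopropane CH2 (C6), which ends up between C1 and C5. No stereocentre is formed, because the carbinol carbon of 8 lies on a mirror plane and both stereocentres of racemic 7 are destroyed. The step needs cleavage of the internal C1–C5 bond and not the external C1–C6 bond, which the tertiary versus primary character of the developing cation and the absence of a good nucleophile (perchlorate, no halide, so no SN2 opening at C6) should secure. It also needs capture by water and not proton loss, which the purely aqueous medium and low temperature favour; the side‑chain hydroxyl could only close an oxetane and should stay a spectator.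

**Step 5**
Reactants: 8 4‑hydroxy‑4‑(2‑hydroxyethyl)cyclohexan‑1‑one; 9 palmitoyl chloride (hexadecanoyl chloride)
Product: 10 2‑(1‑hydroxy‑4‑oxocyclohexyl)ethyl hexadecanoate (target)
Conditions: 9 (1.0 equiv), pyridine, CH2Cl2, −10 to 0 °C
Reagents that add atoms: none
Why: Acylation of a 1,3‑diol with one equivalent of an acid chloride and pyridine (no DMAP) should take place at the primary hydroxyl only, the tertiary hydroxyl and the ketone being inert (chemoselective esterification); no stereocentre is involved.

**Compound list**

1 | 3‑ethoxycyclopent‑2‑en‑1‑one | CCOC1=CC(=O)CC1 | starting material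
2 | ethyl acetate | CCOC(C)=O | starting material
3 | lithium enolate of ethyl acetate (lithium 1‑ethoxyethen‑1‑olate) | [Li+].[O-]C(=C)OCC | intermediate
4 | ethyl 2‑(3‑ethoxy‑1‑hydroxycyclopent‑2‑en‑1‑yl)acetate, racemic (one enantiomer drawn) | CCOC(=O)C[C@]1(O)CCC(OCC)=C1 | intermediate
5 | 3‑ethoxy‑1‑(2‑hydroxyethyl)cyclopent‑2‑en‑1‑ol (diol enol ether), racemic (one enantiomer drawn) | OCC[C@]1(O)CCC(OCC)=C1 | intermediate
6 | 3‑(2‑hydroxyethyl)cyclopent‑2‑en‑1‑one | O=C1C=C(CCO)CC1 | intermediate
7 | 5‑(2‑hydroxyethyl)bicyclo[3.1.0]hexan‑2‑one, racemic, cis‑fused (one enantiomer drawn) | O=C1CC[C@@]2(CCO)C[C@@H]12 | intermediate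
8 | 4‑hydroxy‑4‑(2‑hydroxyethyl)cyclohexan‑1‑one | O=C1CCC(O)(CCO)CC1 | intermediate
9 | palmitoyl chloride (hexadecanoyl chloride) | CCCCCCCCCCCCCCCC(Cl)=O | starting material
10 | 2‑(1‑hydroxy‑4‑oxocyclohexyl)ethyl hexadecanoate | CCCCCCCCCCCCCCCC(=O)OCCC1(O)CCC(=O)CC1 | target

**Totals**

Total step count: 5. Longest linear sequence: 5 steps (from 1).

**Steps most likely to fail**

Step 4. Proton loss from the tertiary cation, followed by migration of the double bond into conjugation, may outrun capture by water. The opening of the internal bond may also be too slow in dilute acid, since the external C1–C6 bond overlaps better with the carbonyl π system, and may then call for acid strengths at which the tertiary alcohol dehydrates. The fallback uses a different ring‑expansion manifold and known chemistry. It sets out from 4. LiAlH4 reduction with a basic aqueous work‑up gives 5, this time isolated. Hydroxyl‑directed Simmons–Smith–Furukawa cyclopropanation (Et2Zn, CH2I2, CH2Cl2, 0 °C) of its enol‑ether double bond gives 5‑ethoxy‑2‑(2‑hydroxyethyl)bicyclo[3.1.0]hexan‑2‑ol F1. Brief treatment with dilute acid (PPTS in wet acetone, or 0.1 M HCl/THF, 0 °C) ionises the tertiary cyclopropylcarbinol, and the ethoxy group pushes open the zero‑bridge bond (alkoxycyclopropylcarbinyl fragmentation, again a five‑to‑six ring expansion) to give 4‑(2‑hydroxyethyl)cyclohex‑3‑en‑1‑one F2. Mukaiyama hydration (Co(acac)2 cat., PhSiH3, O2, i‑PrOH) installs the tertiary hydroxyl in the Markovnikov sense and returns to the route at 8. Material from step 4 that has lost a proton without conjugating is this same olefin and can be fed into the same hydration.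

Step 3. The basic ylide may deprotonate the γ‑position of the β,β‑disubstituted enone (dienolate formation) instead of adding to its hindered β‑carbon, leaving starting material or oligomers. The fallback cyclopropanates an allylic alcohol instead of an enone. From 6, Luche reduction (NaBH4, CeCl3·7H2O, MeOH, 0 °C) gives 3‑(2‑hydroxyethyl)cyclopent‑2‑en‑1‑ol F3. Hydroxyl‑directed Simmons–Smith–Furukawa cyclopropanation (Et2Zn, CH2I2, CH2Cl2, 0 °C to rt) gives 5‑(2‑hydroxyethyl)bicyclo[3.1.0]hexan‑2‑ol F4. Oxidation of the secondary hydroxyl in the presence of the primary one (NaOCl, AcOH) returns to the route at 7.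

Step 1. Proton transfer from C5 of the vinylogous ester to the ester enolate, or retro‑aldol cleavage of the lithium aldolate before the quench, may compete with addition, and 4 may ionise on contact with acid during handling. The fallback uses a different two‑carbon nucleophile, with no aldolate and no ester reduction. From 1, vinylmagnesium bromide (THF, −78 to 0 °C, aq. NaHCO3 work‑up) gives 1‑ethenyl‑3‑ethoxycyclopent‑2‑en‑1‑ol F5. Hydroboration of the terminal double bond with 9‑BBN and oxidation with NaOH/H2O2 gives the diol enol ether 5, which is taken through the acid stage of step 2; the fallback thus comes back to the route at 5.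

**Further compounds**

F1 | step 4 | 5‑ethoxy‑2‑(2‑hydroxyethyl)bicyclo[3.1.0]hexan‑2‑ol, racemic, OH syn to the cyclopropane CH2 (one enantiomer drawn) | OCC[C@]1(O)CC[C@@]2(OCC)C[C@@H]12
F2 | step 4 | 4‑(2‑hydroxyethyl)cyclohex‑3‑en‑1‑one | O=C1CCC(CCO)=CC1
F3 | step 3 | 3‑(2‑hydroxyethyl)cyclopent‑2‑en‑1‑ol, racemic (one enantiomer drawn) | O[C@H]1CCC(CCO)=C1
F4 | step 3 | 5‑(2‑hydroxyethyl)bicyclo[3.1.0]hexan‑2‑ol, racemic, OH syn to the cyclopropane CH2 (one enantiomer drawn) | O[C@H]1CC[C@@]2(CCO)C[C@@H]12
F5 | step 1 | 1‑ethenyl‑3‑ethoxycyclopent‑2‑en‑1‑ol, racemic (one enantiomer drawn) | C=C[C@]1(O)CCC(OCC)=C1
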